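**Retrosynthetic overview**

- Target 23 is the C6 4-methoxybenzoate of diol 21. Diol 21 comes from hydroxy diketone 20 by reduction of the C6 carbonyl directed by the C4 hydroxyl, and 20 from dienone 18 by a 1,6-reduction that places the C8=C9 alkene.
- The strategy rests on this feature (daucane numbering): the seven-membered ring atoms C5–C10, with the C8 methyl and the C6 oxygen, are a 2-methoxy-4-methylphenyl ring, and the quaternary C1 (methyl, next to the C2 ketone) is a carbene carbon inserted between ipso C5 and ortho C10.
- Key disconnection: C1–C5 and C1–C10, by intramolecular Buchner reaction of the α-diazo ethyl ketone 15 to the methoxy-azulenone 17.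
- 15 comes from the (R)-1,3-diol 9, 9 from epoxy alcohol 8 (Sharpless epoxidation, Red-Al), 8 from the (E)-allylic alcohol 7, and 7 from enoate 6, made from aryl bromide 1 and ynoate 2 by syn-carbocupration.
- Ring order: the benzene ring is bought; the cyclopentanone and the seven-membered ring are formed together in step 10; no ring is formed afterwards.

Key step: step 10

Remark: atoms are numbered as in daucane (C1 quaternary CMe, C2 ketone, C3 CH2, C4 carbinol with isopropyl, C5 ring-fusion CH, C6 CH–O, C7 CH2, C8(Me)=C9, C10 CH2); ethyl 4-methylpent-2-ynoate is taken to be purchasable (otherwise one step from 3-methylbut-1-yne and ethyl chloroformate).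

**Route**

Step 1
Reactants: 1 2-bromo-5-methylanisole (2 equiv); 2 ethyl 4-methylpent-2-ynoate
Product: 6 ethyl (E)-3-(2-methoxy-4-methylphenyl)-4-methylpent-2-enoate, via aryllithium 3 (not isolated), via lithium diarylcuprate 4 (not isolated), via alkenylcuprate 5 (not isolated)
Conditions: 1, t-BuLi (2 equiv per ArBr), THF/Et2O, −78 °C; CuI (0.5 equiv per ArLi), −78 → −40 °C; 2, THF, −78 °C; NH4Cl in MeOH/H2O at −78 °C
Reagents that add atoms: none
Why: Lithium–bromine exchange gives the aryllithium, whose Gilman cuprate adds the aryl group and copper syn across the ynoate with aryl at the β-carbon, and protonation of the alkenylcuprate at −78 °C, before it can equilibrate through the allenoate, fixes the aryl group cis to the vinyl hydrogen (syn-carbocupration of an alkynoate).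

Step 2
Reactants: 6 ethyl (E)-3-(2-methoxy-4-methylphenyl)-4-methylpent-2-enoate
Product: 7 (E)-3-(2-methoxy-4-methylphenyl)-4-methylpent-2-en-1-ol
Conditions: i-Bu2AlH (2.5 equiv), CH2Cl2, −78 °C; aq. potassium sodium tartrate
Reagents that add atoms: none
Why: i-Bu2AlH reduces the conjugated ester by two 1,2-hydride additions to the allylic alcohol without touching the trisubstituted alkene or its geometry (ester reduction).

Step 3
Reactants: 7 (E)-3-(2-methoxy-4-methylphenyl)-4-methylpent-2-en-1-ol
Product: 8 [(2R,3R)-3-(2-methoxy-4-methylphenyl)-3-(propan-2-yl)oxiran-2-yl]methanol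
Conditions: Ti(OiPr)4 (0.2 equiv), D-(−)-diethyl tartrate (0.26 equiv), t-BuOOH (2 equiv, anhydrous), 4 Å molecular sieves, CH2Cl2, −20 °C; 10% NaOH in brine, 0 °C; Et3N-deactivated silica
Reagents that add atoms: tert-butyl hydroperoxide, CC(C)(C)OO
Why: Sharpless asymmetric epoxidation with the titanium–D-(−)-tartrate complex, the ligand that gives the 2R series of epoxy alcohols (the L-(+) ligand gives 2S), oxidises one face of the E-alkene so that both new centres are set together as 2R,3R, and the basic work-up spares the acid-labile benzylic epoxide.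

Step 4
Reactants: 8 [(2R,3R)-3-(2-methoxy-4-methylphenyl)-3-(propan-2-yl)oxiran-2-yl]methanol
Product: 9 (3R)-3-(2-methoxy-4-methylphenyl)-4-methylpentane-1,3-diol
Conditions: NaAlH2(OCH2CH2OMe)2 (2 equiv), THF, 0 °C → rt; aq. potassium sodium tartrate
Reagents that add atoms: none
Why: The aluminate formed at the primary hydroxyl delivers hydride intramolecularly to C2, so the epoxide opens to the 1,3-diol and the tertiary benzylic C–O bond with its configuration is kept (Red-Al opening of a 2,3-epoxy alcohol).

Step 5
Reactants: 9 (3R)-3-(2-methoxy-4-methylphenyl)-4-methylpentane-1,3-diol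
Product: 10 (3R)-3-(2-methoxy-4-methylphenyl)-4-methyl-1,3-bis(triethylsilyloxy)pentane
Conditions: Et3SiOTf (2.5 equiv), 2,6-lutidine (4 equiv), CH2Cl2, −78 → 0 °C
Reagents that add atoms: triethylsilyl trifluoromethanesulfonate, CC[Si](CC)(CC)OS(=O)(=O)C(F)(F)F
Why: The silyl triflate with a hindered pyridine base silylates the primary and also the crowded tertiary benzylic hydroxyl without ionising it, and doing so before any ketone is present rules out enol silylation and retro-aldol cleavage later (silyl ether formation).

Step 6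
Reactants: 10 (3R)-3-(2-methoxy-4-methylphenyl)-4-methyl-1,3-bis(triethylsilyloxy)pentane
Product: 11 (3R)-3-(2-methoxy-4-methylphenyl)-4-methyl-3-(triethylsilyloxy)pentanal
Conditions: (COCl)2 (4 equiv), DMSO (8 equiv), CH2Cl2, −78 → −30 °C; Et3N, −78 → 0 °C
Reagents that add atoms: none
Why: Under Swern conditions the chlorosulfonium salt attacks only the unhindered primary silyl ether, which is converted in place into the aldehyde, while the tertiary triethylsilyl ether is too hindered to react (Swern oxidation with oxidative desilylation of a primary triethylsilyl ether).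

Step 7
Reactants: 11 (3R)-3-(2-methoxy-4-methylphenyl)-4-methyl-3-(triethylsilyloxy)pentanal
Product: 12 (5R)-5-(2-methoxy-4-methylphenyl)-6-methyl-5-(triethylsilyloxy)heptan-3-ol (both C3 epimers)
Conditions: EtMgBr (1.5 equiv), THF, −78 °C; sat. aq. NH4Cl at −78 °C
Reagents that add atoms: ethylmagnesium bromide, CC[Mg]Br
Why: Grignard addition to the aldehyde gives the secondary alcohol as an epimer mixture that is of no consequence because this carbon becomes the ketone, and the cold quench prevents silyl migration from the tertiary to the new secondary oxygen.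

Step 8
Reactants: 12 (5R)-5-(2-methoxy-4-methylphenyl)-6-methyl-5-(triethylsilyloxy)heptan-3-ol
Product: 13 (5R)-5-(2-methoxy-4-methylphenyl)-6-methyl-5-(triethylsilyloxy)heptan-3-one
Conditions: Dess–Martin periodinane (1.5 equiv), NaHCO3, CH2Cl2, 0 °C → rt
Reagents that add atoms: none
Why: Dess–Martin oxidation under buffered neutral conditions gives the ethyl ketone without β-elimination of the silyloxy group.

Step 9
Reactants: 13 (5R)-5-(2-methoxy-4-methylphenyl)-6-methyl-5-(triethylsilyloxy)heptan-3-one
Product: 15 (5R)-2-diazo-5-(2-methoxy-4-methylphenyl)-6-methyl-5-(triethylsilyloxy)heptan-3-one, via trifluoroacetyl ketone 14 (not isolated)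
Conditions: LiN(SiMe3)2 (1.1 equiv), THF, −78 °C; CF3CO2CH2CF3 (1.2 equiv), −78 °C; sat. aq. NH4Cl; then MeSO2N3 (1.5 equiv), Et3N (1.5 equiv), H2O (1 equiv), MeCN, rt
Reagents that add atoms: methanesulfonyl azide, CS(=O)(=O)N=[N+]=[N-] (the two nitrogen atoms of 15); 2,2,2-trifluoroethyl trifluoroacetate, O=C(OCC(F)(F)F)C(F)(F)F (trifluoroacetyl group of 14 only)
Why: LiN(SiMe3)2 deprotonates the unhindered ethyl CH2 kinetically (the other α-CH2 is neopentylic), the enolate is C-trifluoroacetylated, and the activated 1,3-dicarbonyl compound takes the diazo group from the sulfonyl azide with loss of the trifluoroacetyl group as the N-acylsulfonamide (detrifluoroacetylative diazo transfer).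

Step 10
Reactants: 15 (5R)-2-diazo-5-(2-methoxy-4-methylphenyl)-6-methyl-5-(triethylsilyloxy)heptan-3-one
Product: 17 (3R,8aR)-4-methoxy-6,8a-dimethyl-3-(propan-2-yl)-3-(triethylsilyloxy)-3,8a-dihydroazulen-1(2H)-one, via norcaradiene 16 (not isolated)
Conditions: Rh2(O2CCF3)4 (1 mol %), CH2Cl2, −20 → 0 °C, slow addition of 15; filtration through basic alumina; used at once
Reagents that add atoms: none
Why: Loss of N2 gives an electrophilic rhodium carbene at C1 that adds across the ipso C5–ortho C10 bond of the anisole ring (intramolecular aromatic cyclopropanation, Buchner reaction), forming C1–C5 and C1–C10, and the norcaradiene 16 then opens by a six-electron disrotatory electrocyclic reaction that breaks C5–C10. The cyclopentanone ring is closed through the three-atom tether C2–C3–C4 in an exo mode at the ipso carbon, the benzene ring becomes the seven-membered ring by ring expansion and not by a cyclisation, and because C1 is quaternary the cycloheptatriene cannot rearomatise or tautomerise by hydrogen shift. The closest known reaction is the rhodium-catalysed cyclisation of 2-diazo-5-arylpentan-3-ones to 8a-methylazulenones, in which a benzylic alkyl group ends trans to the 8a-methyl group. C1 is the only lasting new stereocentre and is set by C4: in the reactive rotamer the small oxygen atom of the silyloxy group lies near the arene plane beside the ortho-methoxy group and the isopropyl group points away from the ring, so the tether reaches one face only and the C1 methyl group ends cis to the silyloxy group and trans to isopropyl. Regioselectivity for C10 over the methoxy-bearing C6 is steric, and addition to the electron-rich arene is favoured over 1,2-hydride shift, insertion into the isopropyl C–H bond and ylide formation at the hindered silyl ether oxygen by the electron-poor carboxylate ligands, the low temperature and the slow addition.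

Step 11
Reactants: 17 (3R,8aR)-4-methoxy-6,8a-dimethyl-3-(propan-2-yl)-3-(triethylsilyloxy)-3,8a-dihydroazulen-1(2H)-one
Product: 18 (3R,3aR,8aR)-6,8a-dimethyl-3-(propan-2-yl)-3-(triethylsilyloxy)-2,3,3a,8a-tetrahydroazulene-1,4-dione (trans-fused)
Conditions: oxalic acid (0.2 equiv), THF/H2O, 0 °C → rt
Reagents that add atoms: water, O
Why: Protonation of the methyl enol ether at C5 gives a dienyl-stabilised oxocarbenium ion that water converts into the C6 ketone under conditions too mild for the acid-induced rearrangement of azulenones to 2-tetralones, and C5, now enolisable, is expected to settle as the trans-fused isomer with hydrogen anti to the C1 methyl group and C6 anti to the isopropyl group, the outcome of both protonation from the less hindered face and equilibration (enol ether hydrolysis).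

Step 12
Reactants: 18 (3R,3aR,8aR)-6,8a-dimethyl-3-(propan-2-yl)-3-(triethylsilyloxy)-2,3,3a,8a-tetrahydroazulene-1,4-dione
Product: 19 (3R,3aR,8aR)-6,8a-dimethyl-3-(propan-2-yl)-3-(triethylsilyloxy)-2,3,3a,5,8,8a-hexahydroazulene-1,4-dione
Conditions: SmI2 (2.5 equiv), THF/MeOH, −78 °C
Reagents that add atoms: none
Why: Two single-electron transfers from divalent samarium with protonation at the diene terminus C10 give a samarium dienolate, whose kinetic protonation at the α-carbon C7 leaves the C8=C9 alkene out of conjugation, while the isolated C2 ketone is not reduced by SmI2 in the absence of a stronger activator (1,6-reduction of a dienone).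

Step 13
Reactants: 19 (3R,3aR,8aR)-6,8a-dimethyl-3-(propan-2-yl)-3-(triethylsilyloxy)-2,3,3a,5,8,8a-hexahydroazulene-1,4-dione
Product: 20 (3R,3aR,8aR)-3-hydroxy-6,8a-dimethyl-3-(propan-2-yl)-2,3,3a,5,8,8a-hexahydroazulene-1,4-dione
Conditions: HF·pyridine, pyridine, THF, 0 °C → rt
Reagents that add atoms: none
Why: Fluoride cleaves the tertiary triethylsilyl ether under buffered, non-basic conditions, so the β-hydroxy ketone is exposed without retro-aldol cleavage, elimination or epimerisation at C5 (fluoride desilylation).

Step 14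
Reactants: 20 (3R,3aR,8aR)-3-hydroxy-6,8a-dimethyl-3-(propan-2-yl)-2,3,3a,5,8,8a-hexahydroazulene-1,4-dione
Product: 21 (3R,3aS,4S,8aR)-3,4-dihydroxy-6,8a-dimethyl-3-(propan-2-yl)-2,3,3a,4,5,8-hexahydroazulen-1(8aH)-one (2-oxo-jaeschkeanadiol)
Conditions: Me4NBH(OAc)3 (3 equiv), MeCN/AcOH (1:1), −30 °C
Reagents that add atoms: none
Why: Exchange of an acetate for the C4 hydroxyl ties the borohydride to that oxygen and the hydride is delivered within the molecule, through a six-membered chair transition state, to the β-face of the C6 carbonyl, which sets the C6 carbinol anti to the C4 oxygen (equatorial), while the C2 carbonyl, next to the quaternary C1 and screened on its β-face by the C1 methyl group, is expected to react more slowly (hydroxyl-directed Saksena–Evans reduction).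

Step 15
Reactants: 21 2-oxo-jaeschkeanadiol; 22 4-methoxybenzoyl chloride
Product: 23 (3R,3aS,4S,8aR)-3-hydroxy-6,8a-dimethyl-1-oxo-3-(propan-2-yl)-1,2,3,3a,4,5,8,8a-octahydroazulen-4-yl 4-methoxybenzoate (target CNP0232277.1)
Conditions: 22 (1.3 equiv), pyridine, DMAP (0.1 equiv), CH2Cl2, 0 °C → rt
Reagents that add atoms: 4-methoxybenzoyl chloride, COc1ccc(C(Cl)=O)cc1
Why: Acyl transfer through the N-acylpyridinium ion esterifies the only secondary hydroxyl, the tertiary C4 hydroxyl being too hindered to react, and no stereocentre is touched (DMAP-catalysed acylation).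

**Compound list**

1 | 2-bromo-5-methylanisole | COc1cc(C)ccc1Br | starting material
2 | ethyl 4-methylpent-2-ynoate | CCOC(=O)C#CC(C)C | starting material
3 | (2-methoxy-4-methylphenyl)lithium | [Li]c1ccc(C)cc1OC | intermediate
4 | lithium bis(2-methoxy-4-methylphenyl)cuprate | [Li+].COc1cc(C)ccc1[Cu-]c1ccc(C)cc1OC | intermediate
5 | lithium alkenyl(aryl)cuprate from syn addition (copper cis to the new aryl group) | [Li+].CCOC(=O)/C([Cu-]c1ccc(C)cc1OC)=C(\C(C)C)c1ccc(C)cc1OC | intermediate
6 | ethyl (E)-3-(2-methoxy-4-methylphenyl)-4-methylpent-2-enoate (aryl cis to the vinyl H) | CCOC(=O)/C=C(\C(C)C)c1ccc(C)cc1OC | intermediate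
7 | (E)-3-(2-methoxy-4-methylphenyl)-4-methylpent-2-en-1-ol | OC/C=C(\C(C)C)c1ccc(C)cc1OC | intermediate
8 | [(2R,3R)-3-(2-methoxy-4-methylphenyl)-3-(propan-2-yl)oxiran-2-yl]methanol | OC[C@H]1O[C@]1(C(C)C)c2ccc(C)cc2OC | intermediate
9 | (3R)-3-(2-methoxy-4-methylphenyl)-4-methylpentane-1,3-diol | OCC[C@@](O)(C(C)C)c1ccc(C)cc1OC | intermediate
10 | (3R)-3-(2-methoxy-4-methylphenyl)-4-methyl-1,3-bis(triethylsilyloxy)pentane | CC[Si](CC)(CC)OCC[C@@](O[Si](CC)(CC)CC)(C(C)C)c1ccc(C)cc1OC | intermediate
11 | (3R)-3-(2-methoxy-4-methylphenyl)-4-methyl-3-(triethylsilyloxy)pentanal | O=CC[C@@](O[Si](CC)(CC)CC)(C(C)C)c1ccc(C)cc1OC | intermediate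
12 | (5R)-5-(2-methoxy-4-methylphenyl)-6-methyl-5-(triethylsilyloxy)heptan-3-ol, both C3 epimers | CCC(O)C[C@@](O[Si](CC)(CC)CC)(C(C)C)c1ccc(C)cc1OC | intermediate
13 | (5R)-5-(2-methoxy-4-methylphenyl)-6-methyl-5-(triethylsilyloxy)heptan-3-one | CCC(=O)C[C@@](O[Si](CC)(CC)CC)(C(C)C)c1ccc(C)cc1OC | intermediate
14 | 2-trifluoroacetyl derivative of 13 (α-trifluoroacetyl ketone) | CC(C(=O)C(F)(F)F)C(=O)C[C@@](O[Si](CC)(CC)CC)(C(C)C)c1ccc(C)cc1OC | intermediate
15 | (5R)-2-diazo-5-(2-methoxy-4-methylphenyl)-6-methyl-5-(triethylsilyloxy)heptan-3-one | CC(=[N+]=[N-])C(=O)C[C@@](O[Si](CC)(CC)CC)(C(C)C)c1ccc(C)cc1OC | intermediate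
16 | norcaradiene valence isomer of 17 (cyclopropane C1–C5–C10, diene C6=C7–C8=C9) | COC1=CC(C)=C[C@@H]2[C@@]3(C)C(=O)C[C@@](O[Si](CC)(CC)CC)(C(C)C)[C@@]123 | intermediate
17 | (3R,8aR)-4-methoxy-6,8a-dimethyl-3-(propan-2-yl)-3-(triethylsilyloxy)-3,8a-dihydroazulen-1(2H)-one (C1 methyl cis to the silyloxy group) | COC1C=C(C)C=C[C@@]2(C)C(=O)C[C@@](O[Si](CC)(CC)CC)(C(C)C)C=12 | intermediate
18 | (3R,3aR,8aR)-6,8a-dimethyl-3-(propan-2-yl)-3-(triethylsilyloxy)-2,3,3a,8a-tetrahydroazulene-1,4-dione, trans-fused | O=C1C=C(C)C=C[C@@]2(C)C(=O)C[C@@](O[Si](CC)(CC)CC)(C(C)C)[C@H]12 | intermediate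
19 | (3R,3aR,8aR)-6,8a-dimethyl-3-(propan-2-yl)-3-(triethylsilyloxy)-2,3,3a,5,8,8a-hexahydroazulene-1,4-dione | O=C1CC(C)=CC[C@@]2(C)C(=O)C[C@@](O[Si](CC)(CC)CC)(C(C)C)[C@H]12 | intermediate
20 | (3R,3aR,8aR)-3-hydroxy-6,8a-dimethyl-3-(propan-2-yl)-2,3,3a,5,8,8a-hexahydroazulene-1,4-dione | O=C1CC(C)=CC[C@@]2(C)C(=O)C[C@@](O)(C(C)C)[C@H]12 | intermediate
21 | (3R,3aS,4S,8aR)-3,4-dihydroxy-6,8a-dimethyl-3-(propan-2-yl)-2,3,3a,4,5,8-hexahydroazulen-1(8aH)-one (2-oxo-jaeschkeanadiol) | O[C@H]1CC(C)=CC[C@@]2(C)C(=O)C[C@@](O)(C(C)C)[C@H]12 | intermediate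
22 | 4-methoxybenzoyl chloride | COc1ccc(C(Cl)=O)cc1 | starting material
23 | (3R,3aS,4S,8aR)-3-hydroxy-6,8a-dimethyl-1-oxo-3-(propan-2-yl)-1,2,3,3a,4,5,8,8a-octahydroazulen-4-yl 4-methoxybenzoate | COc1ccc(C(=O)O[C@H]2CC(C)=CC[C@@]3(C)C(=O)C[C@@](O)(C(C)C)[C@H]23)cc1 | target

**Step count**

Total: 15 steps. Longest linear sequence: 15 steps (1 and 2 to 23); 22 is bought.

**Steps most likely to fail**

1. Step 10 (Buchner reaction).
   - What may go wrong: the fully substituted carbenoid may be lost to hydride migration from its own methyl group (vinyl ketone), or may add too slowly to the crowded ipso–ortho bond, so that insertion into the isopropyl C–H bond or capture by the silyl ether oxygen takes over.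
   - Fallback: it sets out from aldehyde 11 and comes back at azulenone 17. Pinnick oxidation (NaClO2, NaH2PO4, 2-methylbut-2-ene, t-BuOH/H2O) would give (3R)-3-(2-methoxy-4-methylphenyl)-4-methyl-3-(triethylsilyloxy)pentanoic acid F1. Activation with isobutyl chloroformate and N-methylmorpholine would give the mixed carbonic anhydride F2 (not isolated), which diazomethane would convert into the terminal diazo ketone F3. Rh2(OAc)4 in CH2Cl2 would then effect the Buchner reaction of this monosubstituted carbenoid, the best-precedented case and one with no migrating β-hydrogen, to give the 8a-unsubstituted azulenone F4 under the same control by C4. Deprotonation of the ring-fusion C1–H, the most acidic position (LiN(SiMe3)2, THF, −78 °C), and C-methylation of the extended enolate with MeI on the face anti to the isopropyl group would give 17.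

2. Step 12 (1,6-reduction).
   - What may go wrong: the samarium dienolate may be protonated at the γ-carbon C9, which would give the conjugated C7=C8 enone, or the carbonyl groups may be reduced further.
   - Fallback: it sets out from dienone 18 and comes back at 19 without a new compound. Catalytic 1,4-hydrogenation of the s-cis C7=C8–C9=C10 diene with (η6-naphthalene)Cr(CO)3 (zerovalent chromium) under H2 in THF adds hydrogen at the diene termini C7 and C10 and leaves the C8=C9 alkene. This known route from conjugated dienes to the 1,4-dihydro product involves no enolate and therefore no choice of protonation site.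

3. Step 14 (directed reduction).
   - What may go wrong: the C4 hydroxyl is β to both carbonyl groups, so hydride may be delivered to C2 as well as to C6.
   - Fallback: it sets out from 20 and comes back at 23. Excess Me4NBH(OAc)3 (0 °C → rt) would reduce both carbonyl groups by delivery from the C4 hydroxyl and give the triol F5. The C6 hydroxyl, flanked by CH and CH2, would be acylated with 22 (1 equiv, pyridine, DMAP, −20 °C) in preference to the neopentylic C2 hydroxyl, giving the C6 mono-anisoate F6. Dess–Martin oxidation of the remaining secondary hydroxyl would restore the C2 ketone and give 23.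

Further compounds
F1 | step 10 | (3R)-3-(2-methoxy-4-methylphenyl)-4-methyl-3-(triethylsilyloxy)pentanoic acid | O=C(O)C[C@@](O[Si](CC)(CC)CC)(C(C)C)c1ccc(C)cc1OC
F2 | step 10 | isobutyl mixed carbonic anhydride of F1 | CC(C)COC(=O)OC(=O)C[C@@](O[Si](CC)(CC)CC)(C(C)C)c1ccc(C)cc1OC
F3 | step 10 | (4R)-1-diazo-4-(2-methoxy-4-methylphenyl)-5-methyl-4-(triethylsilyloxy)hexan-2-one | [N-]=[N+]=CC(=O)C[C@@](O[Si](CC)(CC)CC)(C(C)C)c1ccc(C)cc1OC
F4 | step 10 | (3R)-4-methoxy-6-methyl-3-(propan-2-yl)-3-(triethylsilyloxy)-3,8a-dihydroazulen-1(2H)-one, 8a-H on the face taken by the methyl group in 17 | COC1C=C(C)C=C[C@H]2C(=O)C[C@@](O[Si](CC)(CC)CC)(C(C)C)C=12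
F0 | step 12 | none | none
F5 | step 14 | triol from reduction of both carbonyl groups of 20 (C2 and C6 hydroxyls anti to the C4 oxygen) | O[C@H]1CC(C)=CC[C@@]2(C)[C@@H](O)C[C@@](O)(C(C)C)[C@H]12
F6 | step 14 | C6 4-methoxybenzoate of triol F5 | COc1ccc(C(=O)O[C@H]2CC(C)=CC[C@@]3(C)[C@@H](O)C[C@@](O)(C(C)C)[C@H]23)cc1
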